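**Plan**

- Retrosynthesis: the three phenol masks come off last. Ring C is cut at O1–C2 and at C3–C(=O)Ar (cyclodehydration, enolate aroylation with 4-methoxybenzoyl chloride), the acyl chain at C4–C4a (aryllithium plus Weinreb amide), and ring A at C8a–C8, C7–C6 and C4a–C8a into a chiral siloxyalkyne and 3-ethoxycyclobutenone.
- Enabling feature: ring A is a hexasubstituted phloroglucinol ring whose C8 carries the 1-arylethyl group between O1 (on C8a) and the C7 oxygen. In a cyclobutenone/siloxyalkyne benzannulation the alkyne supplies C7, C8 and the C7 oxygen, and the cyclobutenone supplies C8a, C4a, C5, C6, O1 and the C5 oxygen. The oxygens therefore arrive as OH (O1), OSi (C7) and OEt (C5), and O1 is the only free phenol when ring C is closed.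
- Forward order: side chain with its stereocentre → siloxyalkyne (steps 1–6) → ring A (step 7) → methoxyacetyl and anisoyl units (steps 8–10) → ring C (step 11) → deprotection (steps 12–13). Ring B and the side-chain arene are bought as such.
- Stereochemistry: the single (R) centre at the benzylic carbon is set by an Evans methylation (step 2) and afterwards only has to survive; no later step creates or touches a stereocentre.

Key step: step 7

Assumption: compounds 1, 2, 13, 20 and 24 are bought.
Remark: the spatial arrangement at the benzylic centre is the same throughout; the descriptor reads S in 9 (and in the alkyne from which 10 derives) only because the CIP ranking of the substituents changes.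
Remark: diketone 26 is drawn in the diketo form; it should exist as a keto–enol/hemiketal mixture, and its C2 centre disappears in step 11.

**Step 1**
Reactants: 1 [4-(benzyloxy)phenyl]acetic acid; 2 (4R)-4-benzyl-1,3-oxazolidin-2-one
Product: 4 (4R)-4-benzyl-3-{[4-(benzyloxy)phenyl]acetyl}-1,3-oxazolidin-2-one, via mixed pivalic anhydride 3 (not isolated)
Conditions: t-BuCOCl, Et3N, THF, −20 °C; then LiCl, 2, −20 °C → rt
Reagents that add atoms: none
Why: N-acylation of the oxazolidinone through the mixed pivalic anhydride (LiCl/Et3N variant), a routine entry to arylacetyl imides that leaves the benzyl ether untouched.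

**Step 2**
Reactants: 4
Product: 6 (4R)-4-benzyl-3-{(2R)-2-[4-(benzyloxy)phenyl]propanoyl}-1,3-oxazolidin-2-one, via sodium Z-enolate 5 (not isolated)
Conditions: NaN(SiMe3)2, THF, −78 °C; MeI, −78 °C; AcOH quench at −78 °C
Reagents that add atoms: iodomethane, CI
Why: Evans auxiliary-controlled enolate alkylation, in which the chelated Z-enolate should be methylated on the face opposite the C4 benzyl group of the (R)-auxiliary, setting the (R) configuration of the benzylic carbon, the only stereocentre of the target.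

**Step 3**
Reactants: 6
Product: 7 (2R)-2-[4-(benzyloxy)phenyl]propan-1-ol
Conditions: LiBH4, H2O (1 equiv), Et2O, 0 °C
Reagents that add atoms: none
Why: Reductive cleavage of the N-acyloxazolidinone by LiBH4, a non-basic hydride reduction that should give the primary alcohol without epimerising the α-aryl centre and return auxiliary 2.

**Step 4**
Reactants: 7
Product: 8 (2R)-2-[4-(benzyloxy)phenyl]propanal
Conditions: Dess–Martin periodinane, CH2Cl2, 0 °C → rt; crude product used at once
Reagents that add atoms: none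
Why: Dess–Martin oxidation, which runs without base near room temperature and is the usual choice for aldehydes that racemise by enolisation, the aldehyde being carried on without chromatography.

**Step 5**
Reactants: 8
Product: 9 1-(benzyloxy)-4-[(2S)-4,4-dibromobut-3-en-2-yl]benzene
Conditions: CBr4, PPh3, CH2Cl2, 0 °C (ylide preformed); then 8, 0 °C
Reagents that add atoms: carbon tetrabromide, BrC(Br)(Br)Br
Why: Ramirez dibromo-olefination (first stage of the Corey–Fuchs sequence) with the non-basic ylide Ph3P=CBr2, which should consume the labile aldehyde faster than it can enolise.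

**Step 6**
Reactants: 9
Product: 12 {[(3R)-3-[4-(benzyloxy)phenyl]but-1-yn-1-yl]oxy}tri(propan-2-yl)silane, via lithium acetylide 10 (not isolated), via lithium ynolate 11 (not isolated)
Conditions: n-BuLi (2.1 equiv), THF, −78 °C; LiOOt-Bu (from t-BuOOH and LiN(SiMe3)2), −78 → 0 °C; i-Pr3SiOTf, −78 → 0 °C
Reagents that add atoms: tert-butyl hydroperoxide, CC(C)(C)OO; triisopropylsilyl trifluoromethanesulfonate, CC(C)[Si](OS(=O)(=O)C(F)(F)F)(C(C)C)C(C)C
Why: The second stage of the Corey–Fuchs sequence gives the lithium acetylide, known oxygen transfer from lithium tert-butyl peroxide converts it into the ynolate, and the bulky silyl triflate silylates on oxygen, while the propargylic centre carries no acidifying group at any point.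

**Step 7**
Reactants: 12; 13 3-ethoxycyclobut-2-en-1-one
Product: 18 2-{(1R)-1-[4-(benzyloxy)phenyl]ethyl}-5-ethoxy-3-[(triisopropylsilyl)oxy]phenol, via vinylketene 14 (not isolated), via vinylcyclobutenone 15 (not isolated), via dienylketene 16 (not isolated), via cyclohexadienone 17 (not isolated)
Conditions: 13 (1.3 equiv), toluene, 80 °C → 110 °C, sealed tube
Reagents that add atoms: none
Why: Danheiser benzannulation: heat should open 13 by 4π electrocyclic cleavage to vinylketene 14, whose ketene C=C adds to the siloxyalkyne in a regioselective [2+2] cycloaddition to give 15; a second 4π opening gives dienylketene 16, ring A closes by 6π electrocyclisation (C4a–C8a) to dienone 17, and tautomerisation gives phenol 18. The closest known reaction type is the thermal annulation of cyclobutenones with trialkylsilyloxyalkynes to resorcinol monosilyl ethers, which has also been applied to siloxyalkynes carrying a propargylic stereocentre. No lasting stereocentre is formed (the ring CH of 15 is lost again), and the propargylic centre of 12 is a spectator because the cascade needs neither base nor acid. The selectivity required is regiochemical: the alkyne carbon bearing the side chain, made nucleophilic by the ynol ether oxygen, must bond to the ketene carbonyl carbon, which places C8 between the free O1–H and the C7 silyl ether. Each oxygen of ring A thus carries a different label (H, Si, Et), which is what later lets ring C close on O1 alone.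

**Step 8**
Reactants: 18
Product: 19 [2-{(1R)-1-[4-(benzyloxy)phenyl]ethyl}-5-ethoxy-3-(methoxymethoxy)phenoxy]tri(propan-2-yl)silane
Conditions: MeOCH2Cl, i-Pr2NEt, CH2Cl2, 0 → 40 °C
Reagents that add atoms: chloromethyl methyl ether, COCCl
Why: O-alkylation of the only free phenol (Williamson-type acetal formation) should give a methoxymethyl ether that masks O1 and acts as the directing group for the next step.

**Step 9**
Reactants: 19; 20 N,2-dimethoxy-N-methylacetamide
Product: 23 1-[3-{(1R)-1-[4-(benzyloxy)phenyl]ethyl}-6-ethoxy-2-hydroxy-4-[(triisopropylsilyl)oxy]phenyl]-2-methoxyethan-1-one, via aryllithium 21 (not isolated), via MOM ketone 22 (not isolated)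
Conditions: n-BuLi, THF, 0 °C; 20, −78 → 0 °C; then 3 M HCl, MeOH, 40 °C
Reagents that add atoms: none
Why: Directed ortho-metalation at the ring C–H flanked by the OMOM and OEt groups (far faster than at the C–H next to the bulky silyl ether or at the hindered tertiary diarylmethine C–H), Weinreb ketone synthesis and acid cleavage of the ortho-acyl MOM ether should forge the C4–C4a bond without any Lewis acid.

**Step 10**
Reactants: 23; 24 4-methoxybenzoyl chloride
Product: 26 1-[3-{(1R)-1-[4-(benzyloxy)phenyl]ethyl}-6-ethoxy-2-hydroxy-4-[(triisopropylsilyl)oxy]phenyl]-2-methoxy-3-(4-methoxyphenyl)propane-1,3-dione, via dilithium dianion 25 (not isolated)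
Conditions: LiN(SiMe3)2 (3.5 equiv), THF, −78 → −10 °C; 24, −78 °C → rt; aq. HCl
Reagents that add atoms: none
Why: Claisen-type C-aroylation of the phenoxide–enolate dianion, the one-flask variant of the Baker–Venkataraman diketone synthesis used for 3-methoxyflavones, under an amide base that the silyl ether and the diarylmethine centre should tolerate.

**Step 11**
Reactants: 26
Product: 27 8-{(1R)-1-[4-(benzyloxy)phenyl]ethyl}-5-ethoxy-3-methoxy-2-(4-methoxyphenyl)-7-[(triisopropylsilyl)oxy]-4H-chromen-4-one
Conditions: p-TsOH·H2O (0.2 equiv), toluene, 80 °C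
Reagents that add atoms: none
Why: Acid-catalysed cyclodehydration of the 2-hydroxyaryl 1,3-diketone should close ring C by attack of the single free phenol oxygen (O1) on the anisoyl carbonyl and loss of water, the ethyl ether on the other ortho oxygen ensuring that only the 8-substituted chromone can form.

**Step 12**
Reactants: 27
Product: 28 8-{(1R)-1-[4-(benzyloxy)phenyl]ethyl}-5-ethoxy-7-hydroxy-3-methoxy-2-(4-methoxyphenyl)-4H-chromen-4-one
Conditions: Bu4NF, AcOH, THF, 0 °C
Reagents that add atoms: none
Why: Fluoride-mediated cleavage of the aryl silyl ether, buffered with acetic acid so that the chromone is not left as a free phenoxide.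

**Step 13**
Reactants: 28
Product: 29 5,7-dihydroxy-8-[(1R)-1-(4-hydroxyphenyl)ethyl]-3-methoxy-2-(4-methoxyphenyl)-4H-chromen-4-one
Conditions: BCl3 (1 M in CH2Cl2, 6 equiv), C6HMe5, CH2Cl2, −78 → 0 °C; MeOH
Reagents that add atoms: none
Why: Lewis-acid ether cleavage: BCl3 with pentamethylbenzene as cation scavenger should remove the benzyl ether at low temperature, and on warming boron bridging the C4 carbonyl and the peri C5 oxygen should direct chloride to the ethyl group, while the 3- and 4'-methyl ethers, which lack this six-membered chelate, should stay.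

**Compound list**

1 | [4-(benzyloxy)phenyl]acetic acid | OC(=O)Cc1ccc(OCc2ccccc2)cc1 | starting material
2 | (4R)-4-benzyl-1,3-oxazolidin-2-one | O=C1N[C@H](Cc2ccccc2)CO1 | starting material
3 | [4-(benzyloxy)phenyl]acetic pivalic anhydride (not isolated) | CC(C)(C)C(=O)OC(=O)Cc1ccc(OCc2ccccc2)cc1 | intermediate
4 | (4R)-4-benzyl-3-{[4-(benzyloxy)phenyl]acetyl}-1,3-oxazolidin-2-one | O=C(Cc1ccc(OCc2ccccc2)cc1)N1[C@H](Cc2ccccc2)COC1=O | intermediate
5 | sodium (Z)-enolate of 4 (not isolated) | [Na]O/C(=C\c1ccc(OCc2ccccc2)cc1)N1[C@H](Cc2ccccc2)COC1=O | intermediate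
6 | (4R)-4-benzyl-3-{(2R)-2-[4-(benzyloxy)phenyl]propanoyl}-1,3-oxazolidin-2-one | O=C([C@H](C)c1ccc(OCc2ccccc2)cc1)N1[C@H](Cc2ccccc2)COC1=O | intermediate
7 | (2R)-2-[4-(benzyloxy)phenyl]propan-1-ol | OC[C@H](C)c1ccc(OCc2ccccc2)cc1 | intermediate
8 | (2R)-2-[4-(benzyloxy)phenyl]propanal | O=C[C@H](C)c1ccc(OCc2ccccc2)cc1 | intermediate
9 | 1-(benzyloxy)-4-[(2S)-4,4-dibromobut-3-en-2-yl]benzene | BrC(Br)=C[C@H](C)c1ccc(OCc2ccccc2)cc1 | intermediate
10 | lithium acetylide of (3S)-3-[4-(benzyloxy)phenyl]but-1-yne (not isolated) | [Li]C#C[C@H](C)c1ccc(OCc2ccccc2)cc1 | intermediate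
11 | lithium (3R)-3-[4-(benzyloxy)phenyl]but-1-yn-1-olate (not isolated) | [Li]OC#C[C@H](C)c1ccc(OCc2ccccc2)cc1 | intermediate
12 | {[(3R)-3-[4-(benzyloxy)phenyl]but-1-yn-1-yl]oxy}tri(propan-2-yl)silane | CC(C)[Si](OC#C[C@H](C)c1ccc(OCc2ccccc2)cc1)(C(C)C)C(C)C | intermediate
13 | 3-ethoxycyclobut-2-en-1-one | CCOC1=CC(=O)C1 | starting material
14 | 3-ethoxybuta-1,3-dien-1-one, the vinylketene (not isolated) | CCOC(=C)C=C=O | intermediate
15 | 2-{(1R)-1-[4-(benzyloxy)phenyl]ethyl}-4-(1-ethoxyethenyl)-3-[(triisopropylsilyl)oxy]cyclobut-2-en-1-one, both epimers at C4 (not isolated) | CCOC(=C)C1C(=O)C([C@H](C)c2ccc(OCc3ccccc3)cc2)=C1O[Si](C(C)C)(C(C)C)C(C)C | intermediate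
16 | (3E)-2-{(1R)-1-[4-(benzyloxy)phenyl]ethyl}-5-ethoxy-3-[(triisopropylsilyl)oxy]hexa-1,3,5-trien-1-one, the dienylketene (not isolated) | CCOC(=C)\C=C(O[Si](C(C)C)(C(C)C)C(C)C)/C(=C=O)[C@H](C)c1ccc(OCc2ccccc2)cc1 | intermediate
17 | 2-{(1R)-1-[4-(benzyloxy)phenyl]ethyl}-5-ethoxy-3-[(triisopropylsilyl)oxy]cyclohexa-2,4-dien-1-one (not isolated) | CCOC1=CC(O[Si](C(C)C)(C(C)C)C(C)C)=C([C@H](C)c2ccc(OCc3ccccc3)cc2)C(=O)C1 | intermediate
18 | 2-{(1R)-1-[4-(benzyloxy)phenyl]ethyl}-5-ethoxy-3-[(triisopropylsilyl)oxy]phenol | CCOc1cc(O)c([C@H](C)c2ccc(OCc3ccccc3)cc2)c(O[Si](C(C)C)(C(C)C)C(C)C)c1 | intermediate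
19 | [2-{(1R)-1-[4-(benzyloxy)phenyl]ethyl}-5-ethoxy-3-(methoxymethoxy)phenoxy]tri(propan-2-yl)silane | CCOc1cc(OCOC)c([C@H](C)c2ccc(OCc3ccccc3)cc2)c(O[Si](C(C)C)(C(C)C)C(C)C)c1 | intermediate
20 | N,2-dimethoxy-N-methylacetamide | COCC(=O)N(C)OC | starting material
21 | aryllithium from 19, lithiated between the OMOM and OEt groups (not isolated) | CCOc1cc(O[Si](C(C)C)(C(C)C)C(C)C)c([C@H](C)c2ccc(OCc3ccccc3)cc2)c(OCOC)c1[Li] | intermediate
22 | 1-[3-{(1R)-1-[4-(benzyloxy)phenyl]ethyl}-6-ethoxy-2-(methoxymethoxy)-4-[(triisopropylsilyl)oxy]phenyl]-2-methoxyethan-1-one (not isolated) | CCOc1cc(O[Si](C(C)C)(C(C)C)C(C)C)c([C@H](C)c2ccc(OCc3ccccc3)cc2)c(OCOC)c1C(=O)COC | intermediate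
23 | 1-[3-{(1R)-1-[4-(benzyloxy)phenyl]ethyl}-6-ethoxy-2-hydroxy-4-[(triisopropylsilyl)oxy]phenyl]-2-methoxyethan-1-one | CCOc1cc(O[Si](C(C)C)(C(C)C)C(C)C)c([C@H](C)c2ccc(OCc3ccccc3)cc2)c(O)c1C(=O)COC | intermediate
24 | 4-methoxybenzoyl chloride | COc1ccc(C(=O)Cl)cc1 | starting material
25 | dilithium phenoxide–(Z)-enolate of 23 (not isolated) | CCOc1cc(O[Si](C(C)C)(C(C)C)C(C)C)c([C@H](C)c2ccc(OCc3ccccc3)cc2)c(O[Li])c1/C(O[Li])=C/OC | intermediate
26 | 1-[3-{(1R)-1-[4-(benzyloxy)phenyl]ethyl}-6-ethoxy-2-hydroxy-4-[(triisopropylsilyl)oxy]phenyl]-2-methoxy-3-(4-methoxyphenyl)propane-1,3-dione, mixture at C2 | CCOc1cc(O[Si](C(C)C)(C(C)C)C(C)C)c([C@H](C)c2ccc(OCc3ccccc3)cc2)c(O)c1C(=O)C(OC)C(=O)c1ccc(OC)cc1 | intermediate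
27 | 8-{(1R)-1-[4-(benzyloxy)phenyl]ethyl}-5-ethoxy-3-methoxy-2-(4-methoxyphenyl)-7-[(triisopropylsilyl)oxy]-4H-chromen-4-one | COc1ccc(-c2oc3c([C@H](C)c4ccc(OCc5ccccc5)cc4)c(O[Si](C(C)C)(C(C)C)C(C)C)cc(OCC)c3c(=O)c2OC)cc1 | intermediate
28 | 8-{(1R)-1-[4-(benzyloxy)phenyl]ethyl}-5-ethoxy-7-hydroxy-3-methoxy-2-(4-methoxyphenyl)-4H-chromen-4-one | COc1ccc(-c2oc3c([C@H](C)c4ccc(OCc5ccccc5)cc4)c(O)cc(OCC)c3c(=O)c2OC)cc1 | intermediate
29 | 5,7-dihydroxy-8-[(1R)-1-(4-hydroxyphenyl)ethyl]-3-methoxy-2-(4-methoxyphenyl)-4H-chromen-4-one | COc1ccc(-c2oc3c([C@H](C)c4ccc(O)cc4)c(O)cc(O)c3c(=O)c2OC)cc1 | target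

**Step count and risks**

Total step count: 13. Longest linear sequence: 13 steps (1 → 29); all other inputs are bought.

Steps most likely to fail:

Step 7. The donor-substituted cyclobutenone may open too slowly, so that oligomerisation of the vinylketene or thermal decay of the siloxyalkyne outruns the [2+2] cycloaddition. The fallback generates the vinylketene by 1,4-dehydrochlorination instead of ring opening and sets out from 12. Commercial ethyl (E)-3-ethoxybut-2-enoate is saponified (NaOH, aq. EtOH) to (E)-3-ethoxybut-2-enoic acid F1, which with (COCl)2 and catalytic DMF in CH2Cl2 should give (E)-3-ethoxybut-2-enoyl chloride F2. Slow addition of F2 to 12 and Et3N in toluene at room temperature should produce vinylketene 14 and from it cyclobutenone 15; warming to 80–110 °C should then lead through 16 and 17 to phenol 18, where the route is rejoined.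

Step 6. Oxygen transfer to the acetylide may be incomplete, silylation may occur on carbon instead of oxygen, and enantiopurity may already have been eroded by enolisation at the aldehyde stage just before. The fallback is a Kowalski ester homologation that bypasses the aldehyde and sets out from imide 6. LiOH/H2O2 (THF–H2O, 0 °C) should give (2R)-2-[4-(benzyloxy)phenyl]propanoic acid F3 with recovery of 2, and Me3SiCHN2 in toluene–MeOH should give methyl (2R)-2-[4-(benzyloxy)phenyl]propanoate F4. Addition of F4 to preformed LiCHBr2 (CH2Br2, lithium 2,2,6,6-tetramethylpiperidide, THF, −78 °C, to limit enolisation of the ester) should give (3R)-3-[4-(benzyloxy)phenyl]-1,1-dibromobutan-2-one F5, held as its enolate by LiN(SiMe3)2. n-BuLi should then trigger the rearrangement to ynolate 11, and i-Pr3SiOTf should give 12, where the route is rejoined.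

Step 13. The 3-methoxy group may be lost through the competing five-membered boron chelate, or cleavage of the less reactive ethyl ether may stay incomplete. The fallback separates the two ether cleavages, avoids the boron halide and sets out from 28. Hydrogenolysis (H2, 10% Pd/C, EtOAc–MeOH, rt) should give 5-ethoxy-7-hydroxy-8-[(1R)-1-(4-hydroxyphenyl)ethyl]-3-methoxy-2-(4-methoxyphenyl)-4H-chromen-4-one F6. MgI2·OEt2 in toluene at 60–80 °C should then cleave only the ether held in the six-membered magnesium chelate with the C4 carbonyl, iodide being a good nucleophile towards the ethyl group, and give target 29.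

**Further compounds**

F1 | step 7 | (E)-3-ethoxybut-2-enoic acid | CCO/C(C)=C/C(O)=O
F2 | step 7 | (E)-3-ethoxybut-2-enoyl chloride | CCO/C(C)=C/C(Cl)=O
F3 | step 6 | (2R)-2-[4-(benzyloxy)phenyl]propanoic acid | OC(=O)[C@H](C)c1ccc(OCc2ccccc2)cc1
F4 | step 6 | methyl (2R)-2-[4-(benzyloxy)phenyl]propanoate | COC(=O)[C@H](C)c1ccc(OCc2ccccc2)cc1
F5 | step 6 | (3R)-3-[4-(benzyloxy)phenyl]-1,1-dibromobutan-2-one | BrC(Br)C(=O)[C@H](C)c1ccc(OCc2ccccc2)cc1
F6 | step 13 | 5-ethoxy-7-hydroxy-8-[(1R)-1-(4-hydroxyphenyl)ethyl]-3-methoxy-2-(4-methoxyphenyl)-4H-chromen-4-one | COc1ccc(-c2oc3c([C@H](C)c4ccc(O)cc4)c(O)cc(OCC)c3c(=O)c2OC)cc1
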